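## Structural features

Ferugin is a daucane sesquiterpene ester built on a trans-fused bicyclo[5.3.0]decane: a cyclopentane (C1–C5) and a cycloheptane (C1, C5–C10) share the C1–C5 bond. Four stereocentres lie in a row around that bond: the quaternary C1 with the angular methyl (β), C5 with an α hydrogen, the fully substituted carbinol C4 (β hydroxyl, α isopropyl) and C6, whose α oxygen carries the 4-hydroxybenzoyl group. The fifth stereocentre, the 9α carbinol, is separated from them by C10 and sits beside the exocyclic C8=C14 methylene. The fragile groups are the aryl ester with its free phenol (basic cleavage, acyl migration to O4 or O9), the tertiary C4 hydroxyl in 1,3-relation to the ester (dehydration under acid), and the allylic alcohol next to a 1,1-disubstituted alkene (ionisation, migration of the alkene into the ring). The real difficulty is the quaternary C1 beside C5 with a trans ring fusion, flanked by the tetrasubstituted C4 and by C6, and the C9 configuration: in the trans-fused system the axial C1 methyl screens the β face of C9, which is the face a hydride would have to use. The key step exploits the fact that, read as a head-to-tail farnesyl chain, the bicycle lacks only the bonds C5–C4 and C1–C10. Both end at C5 and C1, the two carbons of an E-trisubstituted alkene of the open chain, so anti addition of a ketone carbon (C4) and an enol carbon (C10) across that alkene makes both rings, the quaternary centre and the trans fusion together.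

## Logic of the disconnections

33 ⇒ 32. The aryl O–Si bond and the C9–O acyl bond are cut together. The last step should only unmask, and it must leave the C6 ester alone. This requires that methanolysis distinguishes two benzoates; the nitro-substituted one is activated, and the other becomes a deactivated phenoxide as soon as its silyl group is lost.

32 ⇒ 28 + 31. The C6–O acyl bond is cut, which makes the ester formation convergent. Only O6 may be acylated: O4 is tertiary and O9 is already blocked in 28.

31 ⇒ 29. The aryl O–Si bond is cut; the phenol must be masked so that the acid can be activated without self-condensation.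

28 ⇒ 27. The O6–Si bond is cut. The fluoride source must not touch the allylic ester at C9.

27 ⇒ 26. The C9–O bond is cut with inversion. A hydride reaches C9 only from the α face, so the 9α oxygen has to come from a displacement on the 9β alcohol; the ester that results also protects O9. The forward step must be a direct substitution at C9, not attack at C14 or elimination.

26 ⇒ 25. The C9–H bond is cut, which leads back to the enone. The reduction must be 1,2 and face-selective.

25 ⇒ 21. The C8=C14 bond is cut, which removes the last skeletal carbon. Enolisation must go to C8 and not to C10.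

21 ⇒ 19. The bonds C5–C4 and C1–C10 are cut, which opens both rings and removes three stereocentres in one operation. The chain 19 keeps only the E-alkene geometry and the C6 stereocentre. The forward step must start at the ketone, proceed by anti addition across the alkene and end at the enol silane faster than any side reaction of the cation.

19 ⇒ 15 + 17 (from 16). The C4–isopropyl bond is cut. C4 travels at the acid oxidation level, so the ketone appears only in the last step before the cascade and no alcohol has to be unmasked or oxidised beside the enol silane. The organometallic must add once and must not attack silicon.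

15 ⇒ 13. The enol O–Si bond is cut. Enolisation must be kinetic (methyl side) and must select the ketone over the amide.

13 ⇒ 12. The C9=O group is traced back to a terminal alkene, which needs no protecting group on the way. The oxidation must ignore the trisubstituted alkene.

12 ⇒ 11 ⇒ 10 ⇒ 9. The O6–Si bond, then the C6–H bond (asymmetric reduction), then the oxidation are undone. The C6 stereocentre is thus created by reagent control from a racemic coupling product.

9 ⇒ 7 + 8. The C5–C6 bond is cut, which gives two simple fragments. The coupling must keep the E geometry and tolerate the amide.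

7 ⇒ 5 ⇒ 3 ⇒ 1. The amide C–N bond, the oxidation level of C4, and finally the C1–CH3 and C5–I bonds across the alkyne are undone. Syn carbometalation of 1 fixes the E geometry on which the ring fusion later depends.

## Other disconnections considered

Alternative 1: The cut is the C15–C1 bond. The angular methyl is added late to the tetrasubstituted C1=C5 alkene of the bicyclic allylic alcohol A1. In the forward key step Et2Zn/CH2I2, directed by the 6β hydroxyl, gives the cyclopropane A2; unmasking of the C4 ketone and reductive opening of the C15–C5 bond would then leave the methyl on C1 and a C5 enolate that is protonated anti to it.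
- In its favour: every operation is of a well-known type, and the alkene face is fixed by a neighbouring hydroxyl. The C9 oxygen is already present with the α configuration, so the late C9 problem of the chosen plan does not arise; on these two points (precedent and C9) the alternative is the better one. The 6β hydroxyl that directs the reagent has the wrong configuration for the target, but the inversion can be merged with ester formation.
- Against it: the key step makes one lasting C–C bond and no ring, so the whole hydroazulene A1 must exist beforehand. Cyclopropanation of a tetrasubstituted alkene is slow, and the C4 carbinol still has to be made by addition to a hindered ketone.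
- Comparison: on structure the chosen plan gains two rings, two skeletal bonds and three stereocentres in one step against one bond and two stereocentres. On mechanism the alternative is safer. On step economy it is clearly longer.

Alternative 2: The cut is C8–C7 and C10–C1, that is the seven-membered ring, which is assembled from the cyclopentenyl diene A3 and methyl 2-diazobut-3-enoate A4. In the forward key step a dirhodium carboxylate such as Rh2(OAc)4 generates the vinylcarbenoid, which cyclopropanates the silyl enol ether double bond of A3; the cis-divinylcyclopropane undergoes a Cope rearrangement to the cycloheptadiene A5.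
- In its favour: it is convergent and belongs to an established, stereospecific reaction class, so on precedent it is the better plan. C14 arrives as the ester carbon on C8, which is also better than a separate methylenation. The quaternary C1 is set by the C4 stereocentre.
- Against it: A3 needs an enantiopure tertiary silyloxy centre. In A5 the carbon C5 is still sp2, so the ring-fusion hydrogen (trans) and the C6 carbinol must be set afterwards, and the C8=C9 enoate must be transposed into the C8 methylene and C9 carbinol.
- Comparison: on structure it builds one ring and one stereocentre against two rings and three stereocentres. On mechanism it is equal or better. On step economy the work left after the key step is heavier, and the total depends on the access to A3.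

Alternative 3: The cut is the C5–C1 bond of the cyclopentane. (S)-Citronellol A6 is converted into the α-diazo-β-keto ester A7. In the forward key step Rh2(OAc)4 forms a carbenoid that inserts into the tertiary C1–H bond with retention and gives the cyclopentanone A8, with the ester trans to the silyloxyethyl arm.
- In its favour: the absolute configuration of the quaternary carbon comes from the chiral pool and needs no catalyst control; on this point it is the better plan. 1,5-Insertion into a tertiary C–H bond is predictable, and the trans arrangement at C5 is the thermodynamic one.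
- Against it: only the five-membered ring is made. The isopropyl carbinol at C4 (addition to an enolisable β-keto ester is awkward), the entire seven-membered ring, C6, the C8 methylene and the C9 carbinol all remain.
- Comparison: on structure it forms one bond, one ring and two stereocentres. On mechanism it is the more secure. On step economy it is the longest of the four plans.

Key step: step 11

Assumption: daucane numbering is used for all bicyclic compounds (C1 the methyl-bearing ring-fusion carbon, C14 the exocyclic methylene carbon), and α denotes the ring face opposite to the C1 methyl group.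

## Route

Step 1
Reactants: 1 pent-4-yn-1-ol
Product: 3 (4E)-5-iodo-4-methylpent-4-en-1-ol, via alkenylalane 2 (not isolated)
Conditions: Me3Al (3 equiv), Cp2ZrCl2 (0.25 equiv), CH2Cl2, 0 °C → rt; then I2, THF, −30 → 0 °C
Reagents that add atoms: trimethylaluminium C[Al](C)C; iodine II
Why: Negishi zirconium-catalysed carboalumination adds methyl and aluminium syn across the terminal alkyne with aluminium on the terminal carbon, and iodinolysis of the alkenyl–aluminium bond goes with retention, so the E-alkenyl iodide carrying the future C1 methyl results; the hydroxyl travels as its aluminium alkoxide.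

Step 2
Reactants: 3 (4E)-5-iodo-4-methylpent-4-en-1-ol
Product: 5 (4E)-5-iodo-4-methylpent-4-enoic acid, via aldehyde 4 (not isolated)
Conditions: TEMPO (0.2 equiv), PhI(OAc)2 (2.2 equiv), MeCN/H2O 1:1, rt
Reagents that add atoms: water O
Why: Oxoammonium (TEMPO) oxidation with PhI(OAc)2 as terminal oxidant in aqueous acetonitrile takes the primary alcohol through aldehyde 4 and its hydrate to the acid; the alkenyl iodide is inert to these conditions.

Step 3
Reactants: 5 (4E)-5-iodo-4-methylpent-4-enoic acid
Product: 7 (4E)-5-iodo-N-methoxy-N,4-dimethylpent-4-enamide, via acyl imidazole 6 (not isolated)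
Conditions: CDI (1.2 equiv), CH2Cl2, rt; then MeNH(OMe)·HCl (1.5 equiv), rt
Reagents that add atoms: N,O-dimethylhydroxylamine hydrochloride CNOC.Cl
Why: Amide formation through the acyl imidazole; the N-methoxy-N-methyl amide keeps C4 at the acid oxidation level until step 10 and is inert to the steps in between.

Step 4
Reactants: 7 (4E)-5-iodo-N-methoxy-N,4-dimethylpent-4-enamide; 8 pent-4-enal
Product: 9 (4E)-6-hydroxy-N-methoxy-N,4-dimethyldeca-4,9-dienamide (racemic at C6)
Conditions: CrCl2 (4 equiv), NiCl2 (0.02 equiv), DMF, rt
Reagents that add atoms: none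
Why: Nozaki–Hiyama–Kishi coupling: nickel catalysis turns the alkenyl iodide into an alkenyl species of trivalent chromium that adds to the aldehyde only and keeps the E geometry; the amide and the terminal alkene are not touched, and the racemic carbinol is corrected in steps 5 and 6.

Step 5
Reactants: 9 (4E)-6-hydroxy-N-methoxy-N,4-dimethyldeca-4,9-dienamide
Product: 10 (4E)-N-methoxy-N,4-dimethyl-6-oxodeca-4,9-dienamide
Conditions: Dess–Martin periodinane (1.3 equiv), NaHCO3, CH2Cl2, 0 °C → rt
Reagents that add atoms: none
Why: Dess–Martin oxidation of the allylic alcohol to the enone under buffered neutral conditions; no other group in 9 is oxidisable.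

Step 6
Reactants: 10 (4E)-N-methoxy-N,4-dimethyl-6-oxodeca-4,9-dienamide
Product: 11 (4E,6S)-6-hydroxy-N-methoxy-N,4-dimethyldeca-4,9-dienamide
Conditions: (R)-Me-CBS oxazaborolidine (0.2 equiv), catecholborane (1.8 equiv), toluene, −78 °C
Reagents that add atoms: none
Why: Corey–Bakshi–Shibata reduction: the alkenyl group acts as the large ketone substituent, so the (R)-oxazaborolidine directs hydride to the face that gives the (S)-allylic alcohol (C6); catecholborane at −78 °C leaves the terminal alkene and the amide alone.

Step 7
Reactants: 11 (4E,6S)-6-hydroxy-N-methoxy-N,4-dimethyldeca-4,9-dienamide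
Product: 12 (4E,6S)-6-[(tert-butyldimethylsilyl)oxy]-N-methoxy-N,4-dimethyldeca-4,9-dienamide
Conditions: TBSCl (1.3 equiv), imidazole (2.5 equiv), DMF, rt
Reagents that add atoms: tert-butyldimethylsilyl chloride CC(C)(C)[Si](C)(C)Cl
Why: Standard silylation of the secondary alcohol; the bulky, weakly Lewis-basic silyl ether is the group wanted at C6 in step 11.

Step 8
Reactants: 12 (4E,6S)-6-[(tert-butyldimethylsilyl)oxy]-N-methoxy-N,4-dimethyldeca-4,9-dienamide
Product: 13 (4E,6S)-6-[(tert-butyldimethylsilyl)oxy]-N-methoxy-N,4-dimethyl-9-oxodec-4-enamide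
Conditions: PdCl2 (0.1 equiv), CuCl (1 equiv), O2 (1 atm), DMF/H2O 7:1, rt
Reagents that add atoms: water O
Why: Tsuji–Wacker oxidation: divalent palladium activates only the monosubstituted alkene and water adds at the internal carbon (Markovnikov), which gives the methyl ketone; the trisubstituted alkene, the silyl ether and the amide are inert.

Step 9
Reactants: 13 (4E,6S)-6-[(tert-butyldimethylsilyl)oxy]-N-methoxy-N,4-dimethyl-9-oxodec-4-enamide
Product: 15 (4E,6S)-6,9-bis[(tert-butyldimethylsilyl)oxy]-N-methoxy-N,4-dimethyldeca-4,9-dienamide, via lithium enolate 14 (not isolated)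
Conditions: LDA (1.1 equiv), THF, −78 °C; then TBSCl, DMPU, −78 → 0 °C
Reagents that add atoms: tert-butyldimethylsilyl chloride CC(C)(C)[Si](C)(C)Cl
Why: Kinetic enolisation: the hindered amide base removes a proton from the methyl group, the least hindered α-position of the ketone, which is far more acidic than the α-CH2 of the amide; O-silylation of enolate 14 gives the terminal silyl enol ether.

Step 10
Reactants: 15 (4E,6S)-6,9-bis[(tert-butyldimethylsilyl)oxy]-N-methoxy-N,4-dimethyldeca-4,9-dienamide; 16 2-bromopropane
Product: 19 (6E,8S)-8,11-bis[(tert-butyldimethylsilyl)oxy]-2,6-dimethyldodeca-6,11-dien-3-one, via isopropylmagnesium bromide 17 (not isolated), via magnesium hemiaminal 18 (not isolated)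
Conditions: 16, Mg, THF, rt; then 15, THF, 0 °C; pH 7 phosphate buffer
Reagents that add atoms: none
Why: Weinreb ketone synthesis: the Grignard reagent 17 adds once and the magnesium chelate 18 releases the isopropyl ketone only on work-up, when no organometallic is left; silyl ethers and silyl enol ethers are inert to Grignard reagents and the buffered quench spares the enol silane. Making the ketone last in this way avoids any deprotection or oxidation beside the enol silane.

Step 11
Reactants: 19 (6E,8S)-8,11-bis[(tert-butyldimethylsilyl)oxy]-2,6-dimethyldodeca-6,11-dien-3-one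
Product: 21 (1R,4R,5S,6S)-6α-[(tert-butyldimethylsilyl)oxy]-4β-hydroxy-14-nordaucan-9-one, via tertiary cation zwitterion 20 (not isolated)
Conditions: Me2AlCl (2.5 equiv), CH2Cl2, −78 → −40 °C, 19 added slowly (final 0.002 M); aqueous Rochelle salt
Reagents that add atoms: none
Why: Proposed new method: Me2AlCl binds the isopropyl ketone and the E-alkene attacks the activated carbonyl through C5 (Markovnikov), which forms C5–C4 and the aluminate–tertiary cation zwitterion 20; the enol silane carbon C10 then captures C1 (C1–C10) and chloride takes the silyl group, which leaves the C9 ketone. The closest known reaction type is the Lewis-acid Prins (carbonyl-initiated) cation–olefin cyclisation terminated by a silyl enol ether; a 5-endo initiation followed by seven-membered capture has no precedent. Ring 1 (cyclopentane) closes 5-exo-trig at the carbonyl carbon and 5-endo with respect to the alkene, which a cation–olefin process allows because the charge develops at the tertiary C1; ring 2 (cycloheptanone) closes with both enol ether carbons inside the new ring (7-endo), not with that double bond exocyclic. C1 and C5: antiperiplanar addition of C4 and C10 across the E-alkene places H5 and the C1 methyl trans (trans ring fusion) and the methyl cis to the C6 arm. Absolute sense at C1 and C5: the C6 stereocentre, through allylic 1,3-strain, holds H6 in the inside position beside the cis C1 methyl, so the C7 chain stands anti to the incoming carbonyl carbon (on the face from which C10 must reach C1) and the silyloxy group points outward. C4: in the envelope-like transition state the isopropyl group is pseudo-equatorial, away from the C6 arm and the C1 methyl, and the aluminium-bound oxygen pseudo-axial, which gives the 4β oxygen. The step needs ring closure to outrun intermolecular Mukaiyama aldol addition, 1,2-hydride shift or proton loss from 20 and ionisation of the allylic C6–O bond; high dilution with slow addition, the tethered and strongly nucleophilic enol silane, the bulky and poorly Lewis-basic silyl ether at C6 (which also makes a cation at C5 unattractive) and the proton-scavenging methylaluminium reagent at low temperature are the safeguards.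

Step 12
Reactants: 21 (1R,4R,5S,6S)-6α-[(tert-butyldimethylsilyl)oxy]-4β-hydroxy-14-nordaucan-9-one
Product: 25 (1R,4R,5S,6S)-6α-[(tert-butyldimethylsilyl)oxy]-4β-hydroxydauc-8(14)-en-9-one, via dilithium alkoxide enolate 22 (not isolated), via Mannich base 23 (not isolated), via trimethylammonium iodide 24 (not isolated)
Conditions: LDA (2.3 equiv), THF, −78 °C; Me2N=CH2+ I− (Eschenmoser's salt), −78 °C → rt; then MeI, CH2Cl2/Et2O, rt; then aqueous NaHCO3, rt
Reagents that add atoms: dimethylmethyleneiminium iodide C=[N+](C)C.[I-]
Why: α-Methylenation by the Mannich route: the first equivalent of base forms the C4 alkoxide and the second enolises kinetically towards C8, because C10 is neopentyl-like beside the quaternary C1; enolate 22 is aminomethylated by Eschenmoser's salt, and N-methylation followed by base-induced elimination of trimethylamine gives the exocyclic enone.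

Step 13
Reactants: 25 (1R,4R,5S,6S)-6α-[(tert-butyldimethylsilyl)oxy]-4β-hydroxydauc-8(14)-en-9-one
Product: 26 (1R,4R,5S,6S,9R)-6α-[(tert-butyldimethylsilyl)oxy]dauc-8(14)-ene-4β,9β-diol
Conditions: NaBH4, CeCl3·7H2O, MeOH, −78 °C
Reagents that add atoms: none
Why: Luche 1,2-reduction of the enone: in the cycloheptene-like chair that the trans ring fusion enforces (C7–C8–C9–C10 coplanar, C1 and C6 displaced to the β side) the axial C1 methyl covers the β face of C9, so hydride should enter from the open α face and give the 9β alcohol (9R). A direct reduction therefore cannot be relied on for the 9α alcohol, and the configuration is corrected in step 14.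

Step 14
Reactants: 26 (1R,4R,5S,6S,9R)-6α-[(tert-butyldimethylsilyl)oxy]dauc-8(14)-ene-4β,9β-diol
Product: 27 (1R,4R,5S,6S,9S)-6α-[(tert-butyldimethylsilyl)oxy]-4β-hydroxydauc-8(14)-en-9α-yl 4-nitrobenzoate
Conditions: 4-nitrobenzoic acid (3 equiv), PPh3 (3 equiv), DIAD (3 equiv), toluene, 0 °C → rt
Reagents that add atoms: 4-nitrobenzoic acid OC(=O)c1ccc(cc1)[N+](=O)[O-]
Why: Mitsunobu esterification: the alkoxyphosphonium ion of the 9β alcohol is displaced by 4-nitrobenzoate in an SN2 reaction from the open α face, which inverts C9 to the required 9α (9S) configuration; the tertiary C4 hydroxyl does not react, and the ester protects O9 through steps 15 and 17.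

Step 15
Reactants: 27 (1R,4R,5S,6S,9S)-6α-[(tert-butyldimethylsilyl)oxy]-4β-hydroxydauc-8(14)-en-9α-yl 4-nitrobenzoate
Product: 28 (1R,4R,5S,6S,9S)-4β,6α-dihydroxydauc-8(14)-en-9α-yl 4-nitrobenzoate
Conditions: HF·pyridine, pyridine/THF, 0 °C → rt
Reagents that add atoms: none
Why: Fluoride-mediated cleavage of the secondary silyl ether; buffered HF·pyridine leaves the allylic ester, the exocyclic alkene and the tertiary alcohol intact.

Step 16
Reactants: 29 4-hydroxybenzoic acid
Product: 31 4-[(tert-butyldimethylsilyl)oxy]benzoic acid, via silyl ester 30 (not isolated)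
Conditions: TBSCl (2.3 equiv), imidazole (5 equiv), DMF, rt; then AcOH/THF/H2O 3:1:1, rt
Reagents that add atoms: tert-butyldimethylsilyl chloride CC(C)(C)[Si](C)(C)Cl
Why: Silylation of both the phenol and the acid, then selective hydrolysis of the labile silyl ester in aqueous acetic acid, leaves the aryl silyl ether.

Step 17
Reactants: 28 (1R,4R,5S,6S,9S)-4β,6α-dihydroxydauc-8(14)-en-9α-yl 4-nitrobenzoate; 31 4-[(tert-butyldimethylsilyl)oxy]benzoic acid
Product: 32 (1R,4R,5S,6S,9S)-6α-({4-[(tert-butyldimethylsilyl)oxy]benzoyl}oxy)-4β-hydroxydauc-8(14)-en-9α-yl 4-nitrobenzoate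
Conditions: DCC (2 equiv), DMAP (0.5 equiv), CH2Cl2, rt
Reagents that add atoms: none
Why: Steglich esterification: the secondary 6α hydroxyl is the only hydroxyl that can be acylated, since the C4 hydroxyl is tertiary and hindered and O9 is blocked; no stereocentre is touched.

Step 18
Reactants: 32 (1R,4R,5S,6S,9S)-6α-({4-[(tert-butyldimethylsilyl)oxy]benzoyl}oxy)-4β-hydroxydauc-8(14)-en-9α-yl 4-nitrobenzoate
Product: 33 ferugin, (1R,4R,5S,6S,9S)-4β,9α-dihydroxydauc-8(14)-en-6α-yl 4-hydroxybenzoate
Conditions: K2CO3 (2 equiv), MeOH, 0 °C → rt; aqueous NH4Cl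
Reagents that add atoms: none
Why: Potassium carbonate in methanol first cleaves the aryl silyl ether; the resulting 4-oxidobenzoate at C6 is a poor acyl donor, while the electron-poor 4-nitrobenzoate at C9 is transesterified by acyl–oxygen cleavage with retention, which frees the 9α hydroxyl and gives 33.

## Compound list

1 | pent-4-yn-1-ol | C#CCCCO | starting material
2 | alkenylalane: dimethyl{(1E)-5-[(dimethylalumanyl)oxy]-2-methylpent-1-en-1-yl}alumane | C[Al](C)OCCC/C(C)=C/[Al](C)C | intermediate (not isolated)
3 | (4E)-5-iodo-4-methylpent-4-en-1-ol | OCCC/C(C)=C/I | intermediate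
4 | (4E)-5-iodo-4-methylpent-4-enal | O=CCC/C(C)=C/I | intermediate (not isolated)
5 | (4E)-5-iodo-4-methylpent-4-enoic acid | OC(=O)CC/C(C)=C/I | intermediate
6 | (4E)-1-(1H-imidazol-1-yl)-5-iodo-4-methylpent-4-en-1-one | O=C(CC/C(C)=C/I)n1ccnc1 | intermediate (not isolated)
7 | (4E)-5-iodo-N-methoxy-N,4-dimethylpent-4-enamide | CON(C)C(=O)CC/C(C)=C/I | intermediate
8 | pent-4-enal | C=CCCC=O | starting material
9 | (4E)-6-hydroxy-N-methoxy-N,4-dimethyldeca-4,9-dienamide (racemic at C6) | CON(C)C(=O)CC/C(C)=C/C(O)CCC=C | intermediate
10 | (4E)-N-methoxy-N,4-dimethyl-6-oxodeca-4,9-dienamide | CON(C)C(=O)CC/C(C)=C/C(=O)CCC=C | intermediate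
11 | (4E,6S)-6-hydroxy-N-methoxy-N,4-dimethyldeca-4,9-dienamide | CON(C)C(=O)CC/C(C)=C/[C@@H](O)CCC=C | intermediate
12 | (4E,6S)-6-[(tert-butyldimethylsilyl)oxy]-N-methoxy-N,4-dimethyldeca-4,9-dienamide | CON(C)C(=O)CC/C(C)=C/[C@@H](O[Si](C)(C)C(C)(C)C)CCC=C | intermediate
13 | (4E,6S)-6-[(tert-butyldimethylsilyl)oxy]-N-methoxy-N,4-dimethyl-9-oxodec-4-enamide | CON(C)C(=O)CC/C(C)=C/[C@@H](O[Si](C)(C)C(C)(C)C)CCC(C)=O | intermediate
14 | lithium enolate of 13 (terminal C9=C10 enolate) | CON(C)C(=O)CC/C(C)=C/[C@@H](O[Si](C)(C)C(C)(C)C)CCC(=C)O[Li] | intermediate (not isolated)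
15 | (4E,6S)-6,9-bis[(tert-butyldimethylsilyl)oxy]-N-methoxy-N,4-dimethyldeca-4,9-dienamide | CON(C)C(=O)CC/C(C)=C/[C@@H](O[Si](C)(C)C(C)(C)C)CCC(=C)O[Si](C)(C)C(C)(C)C | intermediate
16 | 2-bromopropane | CC(C)Br | starting material
17 | isopropylmagnesium bromide | CC(C)[Mg]Br | intermediate (not isolated)
18 | magnesium hemiaminal (tetrahedral adduct of 15 and 17; C4 unassigned) | CC(C)C(O[Mg]Br)(N(C)OC)CC/C(C)=C/[C@@H](O[Si](C)(C)C(C)(C)C)CCC(=C)O[Si](C)(C)C(C)(C)C | intermediate (not isolated)
19 | (6E,8S)-8,11-bis[(tert-butyldimethylsilyl)oxy]-2,6-dimethyldodeca-6,11-dien-3-one | CC(C)C(=O)CC/C(C)=C/[C@@H](O[Si](C)(C)C(C)(C)C)CCC(=C)O[Si](C)(C)C(C)(C)C | intermediate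
20 | tertiary cation zwitterion (cyclopentyl C1 cation, C4 chlorodimethylaluminate alkoxide; 4β-O, 5α-H, 6S) | C=C(O[Si](C)(C)C(C)(C)C)CC[C@H](O[Si](C)(C)C(C)(C)C)[C@@H]1[C+](C)CC[C@@]1(O[Al-](C)(C)Cl)C(C)C | intermediate (not isolated)
21 | (1R,4R,5S,6S)-6α-[(tert-butyldimethylsilyl)oxy]-4β-hydroxy-14-nordaucan-9-one (trans-fused, 1β-methyl, 5α-H) | C1C[C@H](O[Si](C)(C)C(C)(C)C)[C@@H]2[C@](C)(CC[C@@]2(O)C(C)C)CC1=O | intermediate
22 | dilithium alkoxide enolate of 21 (C4 alkoxide, C8=C9 enolate) | C=1C[C@H](O[Si](C)(C)C(C)(C)C)[C@@H]2[C@](C)(CC[C@@]2(O[Li])C(C)C)CC=1O[Li] | intermediate (not isolated)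
23 | Mannich base: 8-[(dimethylamino)methyl] derivative of 21 (C8 unassigned) | CN(C)CC1C[C@H](O[Si](C)(C)C(C)(C)C)[C@@H]2[C@](C)(CC[C@@]2(O)C(C)C)CC1=O | intermediate (not isolated)
24 | trimethylammonium iodide of 23 | C[N+](C)(C)CC1C[C@H](O[Si](C)(C)C(C)(C)C)[C@@H]2[C@](C)(CC[C@@]2(O)C(C)C)CC1=O.[I-] | intermediate (not isolated)
25 | (1R,4R,5S,6S)-6α-[(tert-butyldimethylsilyl)oxy]-4β-hydroxydauc-8(14)-en-9-one | C=C1C[C@H](O[Si](C)(C)C(C)(C)C)[C@@H]2[C@](C)(CC[C@@]2(O)C(C)C)CC1=O | intermediate
26 | (1R,4R,5S,6S,9R)-6α-[(tert-butyldimethylsilyl)oxy]dauc-8(14)-ene-4β,9β-diol | C=C1C[C@H](O[Si](C)(C)C(C)(C)C)[C@@H]2[C@](C)(CC[C@@]2(O)C(C)C)C[C@H]1O | intermediate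
27 | (1R,4R,5S,6S,9S)-6α-[(tert-butyldimethylsilyl)oxy]-4β-hydroxydauc-8(14)-en-9α-yl 4-nitrobenzoate | C=C1C[C@H](O[Si](C)(C)C(C)(C)C)[C@@H]2[C@](C)(CC[C@@]2(O)C(C)C)C[C@@H]1OC(=O)c1ccc(cc1)[N+](=O)[O-] | intermediate
28 | (1R,4R,5S,6S,9S)-4β,6α-dihydroxydauc-8(14)-en-9α-yl 4-nitrobenzoate | C=C1C[C@H](O)[C@@H]2[C@](C)(CC[C@@]2(O)C(C)C)C[C@@H]1OC(=O)c1ccc(cc1)[N+](=O)[O-] | intermediate
29 | 4-hydroxybenzoic acid | OC(=O)c1ccc(O)cc1 | starting material
30 | tert-butyldimethylsilyl 4-[(tert-butyldimethylsilyl)oxy]benzoate | CC(C)(C)[Si](C)(C)OC(=O)c1ccc(O[Si](C)(C)C(C)(C)C)cc1 | intermediate (not isolated)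
31 | 4-[(tert-butyldimethylsilyl)oxy]benzoic acid | OC(=O)c1ccc(O[Si](C)(C)C(C)(C)C)cc1 | intermediate
32 | (1R,4R,5S,6S,9S)-6α-({4-[(tert-butyldimethylsilyl)oxy]benzoyl}oxy)-4β-hydroxydauc-8(14)-en-9α-yl 4-nitrobenzoate | C=C1C[C@H](OC(=O)c2ccc(O[Si](C)(C)C(C)(C)C)cc2)[C@@H]2[C@](C)(CC[C@@]2(O)C(C)C)C[C@@H]1OC(=O)c1ccc(cc1)[N+](=O)[O-] | intermediate
33 | ferugin, (1R,4R,5S,6S,9S)-4β,9α-dihydroxydauc-8(14)-en-6α-yl 4-hydroxybenzoate | C=C1C[C@H](OC(=O)c2ccc(O)cc2)[C@@H]2[C@](C)(CC[C@@]2(O)C(C)C)C[C@@H]1O | target

## Step count and least certain steps

Total step count: 18. Longest linear sequence: 17 steps (steps 1–15, 17 and 18, from 1); step 16 is a one-step side branch.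

Step 11 (proposed new method).
- What may go wrong: initiation through the 5-endo mode may be too slow, so that intermolecular Mukaiyama aldol addition or loss of the enol silane takes over. After the first bond is formed, 1,2-hydride shift or proton loss from the cyclopentyl cation may outrun closure of the seven-membered ring. The allylic C6–O bond may ionise. If the capture is not strictly anti, the ring fusion or the C4 configuration may leak.
- Fallback, with known reactions only; it sets out from pent-4-enal 8 and returns to the route at 21. The rings are closed one after the other.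
  - Copper-catalysed asymmetric conjugate addition of a vinylalane (chiral N-heterocyclic carbene ligand) to commercial 3-methylcyclopent-2-en-1-one creates the quaternary carbon. The aluminium enolate is trapped with 8 in an anti-selective aldol addition (Zimmerman–Traxler) to give (2S,3R)-3-ethenyl-2-[(1S)-1-hydroxypent-4-en-1-yl]-3-methylcyclopentan-1-one F1.
  - Silylation (TBSCl, imidazole) gives (2S,3R)-2-[(1S)-1-{[tert-butyl(dimethyl)silyl]oxy}pent-4-en-1-yl]-3-ethenyl-3-methylcyclopentan-1-one F2.
  - The organocerium reagent from 17 and CeCl3 adds to the ketone anti to the C5 side chain and gives (1R,2S,3R)-2-[(1S)-1-{[tert-butyl(dimethyl)silyl]oxy}pent-4-en-1-yl]-3-ethenyl-3-methyl-1-(propan-2-yl)cyclopentan-1-ol F3.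
  - Ring-closing metathesis with the second-generation Grubbs catalyst joins the vinyl group and the terminal alkene to the trans-fused cycloheptene (1R,4R,5S,6S)-6α-[(tert-butyldimethylsilyl)oxy]-14-nordauc-9-en-4β-ol F4.
  - Hydroboration with 9-BBN places boron on C9, the alkene carbon remote from the quaternary centre, and oxidation (H2O2, NaOH) gives (1R,4R,5S,6S)-6α-[(tert-butyldimethylsilyl)oxy]-14-nordaucane-4β,9-diol F5 (both C9 epimers).
  - Dess–Martin oxidation returns 21.
  - This detour is shorter on paper but weaker in stereocontrol. The absolute configuration rests on a catalyst-controlled addition to a cyclopentenone. The C5 configuration rests on the small size difference between methyl and vinyl at C1, so the C5 epimer of F1 is to be expected as a by-product and would have to be separated.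

Step 13.
- What may go wrong: poor facial selectivity of the hydride addition, because the bias rests on a single axial methyl group in a seven-membered ring that keeps some flexibility. A mixture of C9 epimers would then enter step 14.
- Fallback: replace substrate control by catalyst control. From 25, reduction with the (S)-Me-CBS oxazaborolidine and catecholborane at −78 °C is matched with the substrate bias and returns to the route at 26; no new compound is made (F0).

Step 14.
- What may go wrong: attack of the carboxylate at C14 (SN2') or elimination towards C10 in place of direct inversion, because the activated alcohol is allylic, lies syn-axial to the C1 methyl and has an antiperiplanar hydrogen on C10.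
- Fallback: set the 9α configuration by reduction and not by substitution. From 25, the (R)-Me-CBS oxazaborolidine with catecholborane directs hydride to the β face against the substrate bias and gives (1R,4R,5S,6S,9S)-6α-[(tert-butyldimethylsilyl)oxy]dauc-8(14)-ene-4β,9α-diol F6; any 26 formed alongside is separated and re-oxidised to 25. Acylation of F6 with 4-nitrobenzoyl chloride, pyridine and DMAP goes with retention and returns to the route at 27.

Step 10.
- What may go wrong: slow addition of the branched Grignard reagent to the amide, which lets α-deprotonation or reduction of the amide by β-hydride transfer compete, or loss of the enol silane during work-up.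
- Fallback: reach the ketone by reduction, addition and oxidation. From 15, DIBAL-H (THF, −78 °C) gives (4E,6S)-6,9-bis[(tert-butyldimethylsilyl)oxy]-4-methyldeca-4,9-dienal F7. Addition of 17 at −78 °C gives (6E,8S)-8,11-bis[(tert-butyldimethylsilyl)oxy]-2,6-dimethyldodeca-6,11-dien-3-ol F8 (both C3 epimers). Pyridine-buffered Dess–Martin oxidation returns to the route at 19.

## Further compounds

F1 | step 11 | (2S,3R)-3-ethenyl-2-[(1S)-1-hydroxypent-4-en-1-yl]-3-methylcyclopentan-1-one | C=CCC[C@H](O)[C@@H]1[C@](C)(CCC1=O)C=C
F2 | step 11 | (2S,3R)-2-[(1S)-1-{[tert-butyl(dimethyl)silyl]oxy}pent-4-en-1-yl]-3-ethenyl-3-methylcyclopentan-1-one | C=CCC[C@H](O[Si](C)(C)C(C)(C)C)[C@@H]1[C@](C)(CCC1=O)C=C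
F3 | step 11 | (1R,2S,3R)-2-[(1S)-1-{[tert-butyl(dimethyl)silyl]oxy}pent-4-en-1-yl]-3-ethenyl-3-methyl-1-(propan-2-yl)cyclopentan-1-ol | C=CCC[C@H](O[Si](C)(C)C(C)(C)C)[C@@H]1[C@](C)(CC[C@@]1(O)C(C)C)C=C
F4 | step 11 | (1R,4R,5S,6S)-6α-[(tert-butyldimethylsilyl)oxy]-14-nordauc-9-en-4β-ol | C1C[C@H](O[Si](C)(C)C(C)(C)C)[C@@H]2[C@](C)(CC[C@@]2(O)C(C)C)C=C1
F5 | step 11 | (1R,4R,5S,6S)-6α-[(tert-butyldimethylsilyl)oxy]-14-nordaucane-4β,9-diol (C9 epimers) | C1C[C@H](O[Si](C)(C)C(C)(C)C)[C@@H]2[C@](C)(CC[C@@]2(O)C(C)C)CC1O
F0 | step 13 | none | none
F6 | step 14 | (1R,4R,5S,6S,9S)-6α-[(tert-butyldimethylsilyl)oxy]dauc-8(14)-ene-4β,9α-diol | C=C1C[C@H](O[Si](C)(C)C(C)(C)C)[C@@H]2[C@](C)(CC[C@@]2(O)C(C)C)C[C@@H]1O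
F7 | step 10 | (4E,6S)-6,9-bis[(tert-butyldimethylsilyl)oxy]-4-methyldeca-4,9-dienal | O=CCC/C(C)=C/[C@@H](O[Si](C)(C)C(C)(C)C)CCC(=C)O[Si](C)(C)C(C)(C)C
F8 | step 10 | (6E,8S)-8,11-bis[(tert-butyldimethylsilyl)oxy]-2,6-dimethyldodeca-6,11-dien-3-ol (C3 epimers) | CC(C)C(O)CC/C(C)=C/[C@@H](O[Si](C)(C)C(C)(C)C)CCC(=C)O[Si](C)(C)C(C)(C)C
A1 | alternative 1 | bicyclic allylic alcohol with tetrasubstituted C1=C5 alkene, 6β-hydroxyl, 9α-silyloxy group and C4 ethylene ketal | C1C[C@@H](O)C2=C(CCC23OCCO3)C[C@@H]1O[Si](C)(C)C(C)(C)C
A2 | alternative 1 | cyclopropane-fused tricycle with the methylene syn to the 6β-hydroxyl | C1C[C@@H](O)[C@@]23C[C@@]2(CCC34OCCO4)C[C@@H]1O[Si](C)(C)C(C)(C)C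
A3 | alternative 2 | tert-butyldimethyl({1-[(5R)-2-methyl-5-(propan-2-yl)-5-(triethylsilyloxy)cyclopent-1-en-1-yl]ethenyl}oxy)silane | C=C(O[Si](C)(C)C(C)(C)C)C1=C(C)CC[C@@]1(O[Si](CC)(CC)CC)C(C)C
A4 | alternative 2 | methyl 2-diazobut-3-enoate | COC(=O)C(=[N+]=[N-])C=C
A5 | alternative 2 | bicyclic cyclohepta-1,4-diene with C14 ester on C8, C6 silyl enol ether and quaternary C1 | COC(=O)C1=CC[C@@]2(C)CC[C@@](O[Si](CC)(CC)CC)(C(C)C)C2=C(O[Si](C)(C)C(C)(C)C)C1
A6 | alternative 3 | (S)-citronellol, (3S)-3,7-dimethyloct-6-en-1-ol | C[C@@H](CCC=C(C)C)CCO
A7 | alternative 3 | methyl (6S)-8-[(tert-butyldimethylsilyl)oxy]-2-diazo-6-methyl-3-oxooctanoate | COC(=O)C(=[N+]=[N-])C(=O)CC[C@H](C)CCO[Si](C)(C)C(C)(C)C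
A8 | alternative 3 | methyl 2-methyl-5-oxo-2-[2-(tert-butyldimethylsilyloxy)ethyl]cyclopentane-1-carboxylate (ester trans to the silyloxyethyl arm) | COC(=O)[C@@H]1[C@](C)(CCC1=O)CCO[Si](C)(C)C(C)(C)C
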